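**Retrosynthetic overview**
- The target comes from a 4'-O-methyl hydroquinone aldehyde by O-sulfation of O-2'/O-5' and then thiolate O-demethylation at O-4'. The para pair O-2'/O-5' is distinguished from O-4' by oxidative demethylation of a 2',4',5'-trimethoxyarene to its p-quinone.
- The aldehyde comes from directed ortho-lithiation and formylation at C-3' of the trimethoxystyryl decalin.
- The styryl decalin comes from acyclic (E,E)-farnesyl-2,4,5-trimethoxybenzene in one enantioselective proton-initiated cascade. The cascade closes rings A and B together. Two 1,2-hydride shifts follow (H-9 to C-8 sets 8S, then H-11 to C-9), and proton loss gives the E C-9=C-11 olefin.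
- The farnesylarene comes from 1-bromo-2,4,5-trimethoxybenzene and (2E,6E)-farnesyl bromide.
- Ring order: the arene is bought, rings A and B form at once in step 2, and no ring is made afterwards.

Assumption: the target is taken as drawn, the free bis(hydrogen sulfate), released from its sodium salt only in the last operation and kept cold.
Numbering: drimane numbers for the terpene (C-4 CMe2, C-5 H, C-8 CHMe, C-9 ylidene carbon, C-10 CMe, C-11 vinylic CH). Primes are used for the arene, with C-1' on C-11.
Note: the chiral ligand of step 2 takes one O-alkylation from (R)-BINOL and is recovered after use. It is treated as a reagent.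

**Step 1**
Reactants: 1 1-bromo-2,4,5-trimethoxybenzene; 2 (2E,6E)-farnesyl bromide
Product: 4 1-[(2E,6E)-farnesyl]-2,4,5-trimethoxybenzene, via 2,4,5-trimethoxyphenyllithium 3 (not isolated)
Conditions: n-BuLi, THF, −78 °C; CuBr·SMe2 (10 mol %), then 2, −78 → 0 °C
Reagents that add atoms: none
Why: Bromine–lithium exchange gives the aryllithium, which under copper catalysis displaces the primary allylic bromide in the SN2 sense (allylic cross-coupling) with both E olefins untouched; no stereocentre is formed.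

**Step 2**
Reactants: 4 1-[(2E,6E)-farnesyl]-2,4,5-trimethoxybenzene
Product: 8 1-{(E)-[(2S,4aS,8aS)-2,5,5,8a-tetramethyloctahydronaphthalen-1(2H)-ylidene]methyl}-2,4,5-trimethoxybenzene, via drim-8-yl cation 5 (not isolated), via drim-9-yl cation 6 (not isolated), via C-11 benzylic cation 7 (not isolated)
Conditions: (R)-2-(2-fluorobenzyloxy)-2'-hydroxy-1,1'-binaphthyl·SnCl4 (2 equiv), toluene, −78 °C, 48 h; then CF3CO2H (5 equiv), SnCl4 (1 equiv), CH2Cl2, −78 → −45 °C; Et3N, −78 °C
Reagents that add atoms: none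
Why: Proposed new method: the chiral Lewis acid-assisted Brønsted acid protonates the terminal isopropylidene on one enantioface (the (R)-ligand is the one that gives the 5S,10S ambrox-type series) and the E,E-triene folds chair–chair (Stork–Eschenmoser), so rings A and B close in one cationic event with trans 5α-H/10β-CH3 fusion and 9α-H (5); with no nucleophile in reach the axial 9α-H migrates suprafacially to the α face of C-8, which fixes the axial 8β-CH3 (8S, 6); a second 1,2-hydride shift from C-11 drains the manifold into the 2,4-dialkoxybenzyl cation 7, far more stable than any tertiary cation on the competing 10-methyl-shift path and so not left again at low temperature; Et3N then removes H-9 with the aryl group turned away from quaternary C-10, giving the E olefin; olefins from early proton loss are re-protonated from the open α face by CF3CO2H·SnCl4 and re-enter the same funnel; the closest known reaction types are the BINOL-ether·SnCl4 enantioselective cyclisation of 2-farnesylphenol derivatives, the acid-induced H-9 to C-8 shift of 9-benzyl drim-8-yl cations, and the E1 dehydration of 11-aryl-11-hydroxydrimanes.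

**Step 3**
Reactants: 8 trimethoxystyryl decalin from step 2
Product: 11 2,3,6-trimethoxy-5-{(E)-[(2S,4aS,8aS)-2,5,5,8a-tetramethyloctahydronaphthalen-1(2H)-ylidene]methyl}benzaldehyde, via C-3' aryllithium 9 (not isolated), via lithium hemiaminal alkoxide 10 (not isolated)
Conditions: n-BuLi, TMEDA, THF, 0 °C; DMF, 0 °C → rt; H2O; recrystallisation (hexane) to raise the ee
Reagents that add atoms: N,N-dimethylformamide, CN(C)C=O
Why: Directed ortho-metalation: C-3' lies between two methoxy groups and is the most acidic, doubly coordinated site, so lithiation and DMF quench (Bouveault-type formylation) place the aldehyde only there, and no stereocentre is touched.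

**Step 4**
Reactants: 11 trimethoxy aldehyde
Product: 13 3,6-dihydroxy-2-methoxy-5-{(E)-[(2S,4aS,8aS)-2,5,5,8a-tetramethyloctahydronaphthalen-1(2H)-ylidene]methyl}benzaldehyde, via methoxy formyl p-quinone 12 (not isolated)
Conditions: (NH4)2Ce(NO3)6 (2.5 equiv), MeCN/H2O, 0 °C, 15 min; then Na2S2O4, EtOAc/H2O, rt, Ar
Reagents that add atoms: water, O
Why: Oxidative demethylation by tetravalent cerium removes only the para-related 2'- and 5'-methoxy groups (water attacks the ipso carbons of the arene radical cation) and leaves the 4'-methoxy group, and dithionite reduces the fragile formylquinone at once, so O-2'/O-5' are freed while O-4' stays blocked without any protecting-group step.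

**Step 5**
Reactants: 13 4'-O-methyl hydroquinone aldehyde
Product: 15 disodium 2',5'-bis(sulfate) of 13, via disodium bis(phenoxide) 14 (not isolated)
Conditions: NaH (2.2 equiv), DMF, 0 °C, Ar; Me3N·SO3 (5 equiv), 0 → 45 °C
Reagents that add atoms: sodium hydride, [Na+].[H-]; sulfur trioxide–trimethylamine complex, C[N+](C)(C)S(=O)(=O)[O-]
Why: O-sulfation: full deprotonation breaks the 2'-OH···O=CH hydrogen bond so that both phenoxides attack sulfur of the amine–SO3 complex, and the only other oxygen is a methyl ether, so the sulfate pattern is unambiguous.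

**Step 6**
Reactants: 15 disodium 4'-O-methyl bis(sulfate)
Product: 17 target CNP0309628.1 as the free bis(hydrogen sulfate), via trisodium salt 16 (not isolated)
Conditions: NaSEt (5 equiv), DMF, 90 °C; then 1 M HCl, 0 °C, C18 desalting, lyophilisation
Reagents that add atoms: none
Why: SN2 O-demethylation by a soft thiolate: the 4'-methoxy group is the only methyl ether and its phenoxide leaving group is stabilised by the ortho formyl group, anionic aryl sulfate monoesters resist bases and nucleophiles, any 5' to 4' sulfate migration is uphill because the more acidic O-4' prefers to stay the phenoxide, and cold acid then protonates the salt.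

**Compound list**
1 | 1-bromo-2,4,5-trimethoxybenzene | COc1cc(OC)c(OC)cc1Br | starting material
2 | (2E,6E)-farnesyl bromide | CC(C)=CCC/C(C)=C/CC/C(C)=C/CBr | starting material
3 | 2,4,5-trimethoxyphenyllithium | COc1cc(OC)c(OC)cc1[Li] | intermediate
4 | 1-[(2E,6E)-farnesyl]-2,4,5-trimethoxybenzene | CC(C)=CCC/C(C)=C/CC/C(C)=C/Cc1cc(OC)c(OC)cc1OC | intermediate
5 | 11-(2,4,5-trimethoxyphenyl)drim-8-yl cation (5α-H, 10β-CH3, 9α-H) | C[C+]1CC[C@H]2C(C)(C)CCC[C@]2(C)[C@H]1Cc1cc(OC)c(OC)cc1OC | intermediate
6 | 11-(2,4,5-trimethoxyphenyl)drim-9-yl cation (8α-H, 8β-CH3) | C[C@H]1CC[C@H]2C(C)(C)CCC[C@]2(C)[C+]1Cc1cc(OC)c(OC)cc1OC | intermediate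
7 | 11-(2,4,5-trimethoxyphenyl)driman-11-yl benzylic cation (8β-CH3, 9α-H) | C[C@H]1CC[C@H]2C(C)(C)CCC[C@]2(C)[C@H]1[CH+]c1cc(OC)c(OC)cc1OC | intermediate
8 | 1-{(E)-[(2S,4aS,8aS)-2,5,5,8a-tetramethyloctahydronaphthalen-1(2H)-ylidene]methyl}-2,4,5-trimethoxybenzene | C[C@H]1CC[C@H]2C(C)(C)CCC[C@]2(C)/C1=C/c1cc(OC)c(OC)cc1OC | intermediate
9 | 3'-lithio derivative of 8 | C[C@H]1CC[C@H]2C(C)(C)CCC[C@]2(C)/C1=C/c1cc(OC)c(OC)c([Li])c1OC | intermediate
10 | lithium α-(dimethylamino)benzyl alkoxide from 9 and DMF (both configurations at the new carbinol carbon) | C[C@H]1CC[C@H]2C(C)(C)CCC[C@]2(C)/C1=C/c1cc(OC)c(OC)c(C(O[Li])N(C)C)c1OC | intermediate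
11 | 2,3,6-trimethoxy-5-{(E)-[(2S,4aS,8aS)-decalinylidene]methyl}benzaldehyde | C[C@H]1CC[C@H]2C(C)(C)CCC[C@]2(C)/C1=C/c1cc(OC)c(OC)c(C=O)c1OC | intermediate
12 | 2-methoxy-3,6-dioxo-5-{(E)-[(2S,4aS,8aS)-decalinylidene]methyl}cyclohexa-1,4-diene-1-carbaldehyde | C[C@H]1CC[C@H]2C(C)(C)CCC[C@]2(C)/C1=C/C1=CC(=O)C(OC)=C(C=O)C1=O | intermediate
13 | 3,6-dihydroxy-2-methoxy-5-{(E)-[(2S,4aS,8aS)-decalinylidene]methyl}benzaldehyde | C[C@H]1CC[C@H]2C(C)(C)CCC[C@]2(C)/C1=C/c1cc(O)c(OC)c(C=O)c1O | intermediate
14 | disodium 2',5'-bis(phenoxide) of 13 | C[C@H]1CC[C@H]2C(C)(C)CCC[C@]2(C)/C1=C/c1cc([O-])c(OC)c(C=O)c1[O-].[Na+].[Na+] | intermediate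
15 | disodium 2',5'-bis(sulfate) of 13 | C[C@H]1CC[C@H]2C(C)(C)CCC[C@]2(C)/C1=C/c1cc(OS(=O)(=O)[O-])c(OC)c(C=O)c1OS(=O)(=O)[O-].[Na+].[Na+] | intermediate
16 | trisodium salt of the target (4'-phenoxide, 2'- and 5'-sulfates) | C[C@H]1CC[C@H]2C(C)(C)CCC[C@]2(C)/C1=C/c1cc(OS(=O)(=O)[O-])c([O-])c(C=O)c1OS(=O)(=O)[O-].[Na+].[Na+].[Na+] | intermediate
17 | CNP0309628.1: 3'-formyl-4'-hydroxy-1'-{(E)-[(2S,4aS,8aS)-2,5,5,8a-tetramethyloctahydronaphthalen-1(2H)-ylidene]methyl}benzene-2',5'-diyl bis(hydrogen sulfate) | C[C@H]1CC[C@H]2C(C)(C)CCC[C@]2(C)/C1=C/c1cc(OS(=O)(=O)O)c(O)c(C=O)c1OS(=O)(=O)O | target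

**Total step count:** 6. **Longest linear sequence:** 6 (from 1 or 2).

**The three steps most likely to fail**

**Step 2.** The hydride-shift termination may lose to simple proton loss at C-8, to the 10-methyl-shift path, or to Friedel–Crafts closure at C-6'. The fallback sets out from 4 and comes back at 8.
- Stop the same chiral-acid bicyclisation after its first stage. Cation 5 then only loses a proton, giving the drim-7-en-11-yl arene F1 together with the drim-8(12)-en-11-yl arene F2.
- Hydrogenate the mixture (H2, PtO2, EtOAc/AcOH) from the open α face, since the β face is screened by the axial 10-CH3. Both olefins converge on the 8β-methyl-9α-H drimanyl arene F3, and C-8 is set by substrate control.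
- Abstract the benzylic hydride with DDQ (CH2Cl2, rt). This makes cation 7 by oxidation instead of by hydride shifts, and loss of H-9 gives 8.

**Step 4.** The formyl group raises the oxidation potential of the arene toward that of the styrene, and the formylquinone 12 is very electrophilic. The fallback sets out from 8 and comes back at 13.
- Oxidise before the aldehyde is present. (NH4)2Ce(NO3)6 acts on the more electron-rich 8 (MeCN/H2O, 0 °C) to give the methoxy-p-quinone F4.
- Na2S2O4 reduces it to the methoxyhydroquinone F5.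
- Magnesium-phenoxide ortho-formylation (MgCl2, Et3N, paraformaldehyde, MeCN, reflux, Ar) places the aldehyde at C-3'. That position is ortho to 2'-OH and is also activated by the 4'-methoxy group. The product is 13.

**Step 6.** Demethylation on a dianionic bis(sulfate) bearing an aldehyde may be slow or may cost a sulfate. The hindered 2'-sulfation of step 5 shares this risk. The fallback sets out from 13 and comes back at 17.
- Carry the sulfates as neutral diesters. Cl3CCH2OSO2Cl, Et3N and DMAP in THF give the bis(2,2,2-trichloroethyl sulfate) F6.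
- BCl3 (CH2Cl2, −78 → 0 °C), chelated by the formyl oxygen, cleaves the 4'-methyl ether to give the 4'-phenol bis(trichloroethyl sulfate) F7.
- Zn and HCO2NH4 in MeOH at rt remove both trichloroethyl groups to give the diammonium bis(sulfate) F8.
- Cold 1 M HCl with C18 desalting gives 17.

**Further compounds**
F1 | step 2 | 11-(2,4,5-trimethoxyphenyl)drim-7-ene (5α-H, 9α-H, 10β-CH3) | CC1=CC[C@H]2C(C)(C)CCC[C@]2(C)[C@H]1Cc1cc(OC)c(OC)cc1OC
F2 | step 2 | 11-(2,4,5-trimethoxyphenyl)drim-8(12)-ene (5α-H, 9α-H, 10β-CH3) | C=C1CC[C@H]2C(C)(C)CCC[C@]2(C)[C@H]1Cc1cc(OC)c(OC)cc1OC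
F3 | step 2 | 11-(2,4,5-trimethoxyphenyl)drimane (8β-CH3, 9α-H) | C[C@H]1CC[C@H]2C(C)(C)CCC[C@]2(C)[C@H]1Cc1cc(OC)c(OC)cc1OC
F4 | step 4 | 2-methoxy-5-{(E)-[(2S,4aS,8aS)-decalinylidene]methyl}-1,4-benzoquinone | C[C@H]1CC[C@H]2C(C)(C)CCC[C@]2(C)/C1=C/C1=CC(=O)C(OC)=CC1=O
F5 | step 4 | 2-methoxy-5-{(E)-[(2S,4aS,8aS)-decalinylidene]methyl}benzene-1,4-diol | C[C@H]1CC[C@H]2C(C)(C)CCC[C@]2(C)/C1=C/c1cc(O)c(OC)cc1O
F6 | step 6 | 2',5'-bis(2,2,2-trichloroethyl sulfate) of 13 | C[C@H]1CC[C@H]2C(C)(C)CCC[C@]2(C)/C1=C/c1cc(OS(=O)(=O)OCC(Cl)(Cl)Cl)c(OC)c(C=O)c1OS(=O)(=O)OCC(Cl)(Cl)Cl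
F7 | step 6 | 4'-phenol 2',5'-bis(2,2,2-trichloroethyl sulfate) | C[C@H]1CC[C@H]2C(C)(C)CCC[C@]2(C)/C1=C/c1cc(OS(=O)(=O)OCC(Cl)(Cl)Cl)c(O)c(C=O)c1OS(=O)(=O)OCC(Cl)(Cl)Cl
F8 | step 6 | diammonium salt of the target | C[C@H]1CC[C@H]2C(C)(C)CCC[C@]2(C)/C1=C/c1cc(OS(=O)(=O)[O-])c(O)c(C=O)c1OS(=O)(=O)[O-].[NH4+].[NH4+]
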